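**Retrosynthetic overview**

1. The strategy rests on ring C, a benzene ring carrying the ring B oxygen at C1, the ring E oxygen at C4, hydroxyls at C2 and C6 and hydrogens at C3 and C5, which links the A-B-D-J half to the E-F-G-H-I half.
2. Ring C is the only ring built: a benzannulation of 4-aryloxy-3-ethoxycyclobutenone 29 (ring B half) with aryl ethynyl ether 16 (ring E half) makes C2–C3 and C4–C5 and closes the ring; BBr3 then frees all 24 hydroxyls.
3. 29 comes from ring B phenol 22 (O-alkylation, aryloxyketene plus ethoxyacetylene); 16 comes from ring E phenol 11 (trichloroethylene, then n-BuLi).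
4. Both phenols derive from one fluoroaldehyde, 8: SNAr on 2,6-difluoro-4-methoxybenzaldehyde with biaryl phenol 6, a formyl-to-hydroxyl Baeyer–Villiger exchange for the crowded central oxygen, and copper-catalysed arylation for ring A.
5. Biaryl phenol 6 (used three times, as D-J, F-G and H-I) comes from a Suzuki coupling followed by Baeyer–Villiger oxidation.

Key step: step 16

Remark on the chemistry: the target has no stereocentre and its three biaryl axes are not stereogenic (rings J, G and I are symmetric about the axis), so no stereocontrol is needed; compounds 1, 3, 7, 12, 20, 23 and 26 are taken as commercial.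

Abbreviations in names: ArO = 2,4,6-trimethoxy-3-(2,4,6-trimethoxyphenyl)phenoxy; E-half aryloxy = 4-methoxy-2,6-bis(ArO)phenoxy; B-half aryloxy = 2-(3,5-dimethoxyphenoxy)-5-methoxy-3-(ArO)phenoxy.

**Route**

Step 1
Reactants: 1 2,4,6-trimethoxybenzaldehyde
Product: 2 3-bromo-2,4,6-trimethoxybenzaldehyde
Conditions: NBS (1.05 equiv), MeCN, 0 °C to rt
Reagents that add atoms: N-bromosuccinimide, O=C1CCC(=O)N1Br
Why: Electrophilic aromatic bromination at one of the two equivalent free positions, each activated by three methoxy groups; the first bromine and the formyl group should slow a second substitution.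

Step 2
Reactants: 2 3-bromo-2,4,6-trimethoxybenzaldehyde; 3 2,4,6-trimethoxyphenylboronic acid
Product: 4 2,4,6-trimethoxy-3-(2,4,6-trimethoxyphenyl)benzaldehyde
Conditions: 3 (1.8 equiv), Pd(OAc)2 (5 mol%), SPhos (10 mol%), K3PO4 (3 equiv), toluene/H2O 10:1, 90 °C
Reagents that add atoms: none
Why: Suzuki–Miyaura coupling with a palladium catalyst carrying the bulky biaryl phosphine SPhos, the established system for tetra-ortho-substituted biaryls; the formyl group speeds oxidative addition and the excess of 3 covers protodeboronation.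

Step 3
Reactants: 4 2,4,6-trimethoxy-3-(2,4,6-trimethoxyphenyl)benzaldehyde
Product: 6 2,4,6-trimethoxy-3-(2,4,6-trimethoxyphenyl)phenol (ArOH), via aryl formate 5 (not isolated)
Conditions: mCPBA (1.2 equiv), CH2Cl2, 0 °C; then K2CO3 (cat.), MeOH, rt
Reagents that add atoms: meta-chloroperoxybenzoic acid, OOC(=O)c1cccc(Cl)c1
Why: Baeyer–Villiger (Dakin-type) oxidation of an electron-rich benzaldehyde, in which the trioxygenated aryl group migrates in preference to hydrogen to give formate 5, which mild methanolysis converts to the phenol.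

Step 4
Reactants: 6 2,4,6-trimethoxy-3-(2,4,6-trimethoxyphenyl)phenol; 7 2,6-difluoro-4-methoxybenzaldehyde
Product: 8 2-fluoro-4-methoxy-6-(ArO)benzaldehyde
Conditions: 7 (3 equiv, excess recovered), K2CO3, DMF, 70 °C
Reagents that add atoms: none
Why: Nucleophilic aromatic substitution (SNAr) of a fluoride ortho to the formyl group by the phenoxide of 6; the excess of 7 and the deactivation by the first aryloxy group should hold the reaction at monosubstitution.

Step 5
Reactants: 8 2-fluoro-4-methoxy-6-(ArO)benzaldehyde; 6 2,4,6-trimethoxy-3-(2,4,6-trimethoxyphenyl)phenol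
Product: 9 4-methoxy-2,6-bis(ArO)benzaldehyde
Conditions: 6 (1.3 equiv), Cs2CO3, DMF, 110 °C
Reagents that add atoms: none
Why: Second SNAr at the remaining fluoride, which is still ortho to the formyl group and lies on the far side of it from the first aryloxy group, driven by the cesium phenoxide at higher temperature.

Step 6
Reactants: 9 4-methoxy-2,6-bis(ArO)benzaldehyde
Product: 11 4-methoxy-2,6-bis(ArO)phenol (ring E phenol), via aryl formate 10 (not isolated)
Conditions: mCPBA (1.3 equiv), CH2Cl2, 0 °C to rt; then K2CO3 (cat.), MeOH, rt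
Reagents that add atoms: meta-chloroperoxybenzoic acid, OOC(=O)c1cccc(Cl)c1
Why: Baeyer–Villiger oxidation with migration of the 2,4,6-trioxygenated ring, then methanolysis of formate 10, which puts the central hydroxyl of ring E between both aryloxy groups without any etherification at that crowded position.

Step 7
Reactants: 11 4-methoxy-2,6-bis(ArO)phenol; 12 trichloroethylene
Product: 13 (E)-1,2-dichlorovinyl 4-methoxy-2,6-bis(ArO)phenyl ether
Conditions: 12 (3 equiv), Cs2CO3 (2 equiv), DMF, 60 °C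
Reagents that add atoms: none
Why: Base-mediated addition of the phenoxide to dichloroacetylene formed in situ from trichloroethylene (first stage of the Greene ynol ether synthesis); anti addition gives the E dichlorovinyl ether and the small linear electrophile tolerates the crowded oxygen.

Step 8
Reactants: 13 (E)-1,2-dichlorovinyl 4-methoxy-2,6-bis(ArO)phenyl ether
Product: 16 ethynyl 4-methoxy-2,6-bis(ArO)phenyl ether, via chloroethynyl ether 14 (not isolated), via lithium acetylide 15 (not isolated)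
Conditions: n-BuLi (2.3 equiv), THF, −78 °C to −40 °C; then MeOH, −78 °C; used promptly
Reagents that add atoms: none
Why: Elimination followed by lithium–halogen exchange (second stage of the Greene ynol ether synthesis): n-BuLi removes HCl to give chloroalkyne 14 and exchanges its chlorine to give acetylide 15, which is protonated cold; at −78 °C these events should outrun ortho-lithiation of the methoxyarenes.

Step 9
Reactants: 8 2-fluoro-4-methoxy-6-(ArO)benzaldehyde
Product: 17 2-benzyloxy-4-methoxy-6-(ArO)benzaldehyde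
Conditions: BnOH (1.5 equiv), Cs2CO3, DMF, 70 °C
Reagents that add atoms: benzyl alcohol, OCc1ccccc1
Why: SNAr of the remaining ortho-fluoride by benzyl alkoxide, which installs the future ring B hydroxyl as a benzyl ether orthogonal to the methyl ethers.

Step 10
Reactants: 17 2-benzyloxy-4-methoxy-6-(ArO)benzaldehyde
Product: 19 2-benzyloxy-4-methoxy-6-(ArO)phenol, via aryl formate 18 (not isolated)
Conditions: mCPBA (1.3 equiv), CH2Cl2, 0 °C to rt; then K2CO3 (cat.), MeOH, rt
Reagents that add atoms: meta-chloroperoxybenzoic acid, OOC(=O)c1cccc(Cl)c1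
Why: Baeyer–Villiger oxidation and methanolysis as in steps 3 and 6, turning the formyl carbon into the central oxygen of ring B; the benzyl ether is inert to the peracid.

Step 11
Reactants: 19 2-benzyloxy-4-methoxy-6-(ArO)phenol; 20 1-iodo-3,5-dimethoxybenzene
Product: 21 1-benzyloxy-2-(3,5-dimethoxyphenoxy)-5-methoxy-3-(ArO)benzene
Conditions: 20 (1.5 equiv), CuI (10 mol%), picolinic acid (20 mol%), K3PO4 (2 equiv), DMSO, 90 °C, Ar
Reagents that add atoms: none
Why: Copper-catalysed Ullmann-type diaryl ether synthesis; picolinic acid-ligated copper is known to arylate 2,6-disubstituted phenols and the aryl iodide is unhindered, so the crowding lies on the nucleophile only.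

Step 12
Reactants: 21 1-benzyloxy-2-(3,5-dimethoxyphenoxy)-5-methoxy-3-(ArO)benzene
Product: 22 2-(3,5-dimethoxyphenoxy)-5-methoxy-3-(ArO)phenol (ring B phenol)
Conditions: H2 (1 atm), 10% Pd/C, EtOAc/EtOH, rt
Reagents that add atoms: none
Why: Hydrogenolysis of the benzyl ether over palladium on carbon, which leaves diaryl ethers and methyl ethers untouched.

Step 13
Reactants: 22 2-(3,5-dimethoxyphenoxy)-5-methoxy-3-(ArO)phenol; 23 methyl bromoacetate
Product: 24 methyl (B-half aryloxy)acetate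
Conditions: 23 (1.3 equiv), K2CO3, acetone, reflux
Reagents that add atoms: none
Why: Williamson O-alkylation of the phenoxide by an α-bromo ester (SN2).

Step 14
Reactants: 24 methyl (B-half aryloxy)acetate
Product: 25 (B-half aryloxy)acetic acid
Conditions: LiOH·H2O, THF/MeOH/H2O, rt; then 1 M HCl
Reagents that add atoms: water (as LiOH/H2O), O
Why: Saponification of the methyl ester; the aryl ethers are stable to hydroxide.

Step 15
Reactants: 25 (B-half aryloxy)acetic acid; 26 ethoxyacetylene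
Product: 29 4-(B-half aryloxy)-3-ethoxycyclobut-2-en-1-one (racemic), via acid chloride 27 (not isolated), via aryloxyketene 28 (not isolated)
Conditions: (COCl)2, DMF (cat.), CH2Cl2, 0 °C to rt, evaporate; then slow addition to 26 (4 equiv) and Et3N (1.5 equiv), CH2Cl2, rt to 35 °C
Reagents that add atoms: none
Why: Acid chloride formation, dehydrochlorination to aryloxyketene 28 and ketene–ynol ether [2+2] cycloaddition (the known route to 4-substituted 3-ethoxycyclobutenones), in which the nucleophilic terminal carbon of ethoxyacetylene bonds to the ketene carbonyl carbon and so fixes the 3-ethoxy-4-aryloxy pattern; the new sp3 centre is racemic and disappears in step 16.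

Step 16
Reactants: 29 4-(B-half aryloxy)-3-ethoxycyclobut-2-en-1-one; 16 ethynyl 4-methoxy-2,6-bis(ArO)phenyl ether
Product: 34 2-(B-half aryloxy)-3-ethoxy-5-(E-half aryloxy)phenol (ten-ring phenol with one ethyl and 22 methyl ethers), via vinylketene 30 (not isolated), via 4-vinylcyclobutenone 31 (not isolated), via dienylketene 32 (not isolated), via cyclohexadienone 33 (not isolated)
Conditions: 16 (1.3 equiv), degassed toluene (0.1 M), 110–120 °C, sealed tube, Ar
Reagents that add atoms: none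
Why: Proposed new method: heating opens cyclobutenone 29 by a four-electron conrotatory electrocyclic reaction, the 4-aryloxy donor turning outward, to vinylketene 30, whose ketene C=C adds [2+2] to ynol ether 16 to give 4-vinylcyclobutenone 31; a second, reversible four-electron opening gives dienylketene 32, which closes to cyclohexadienone 33 and tautomerises to phenol 34. The closest known reaction type is the Danheiser benzannulation of cyclobutenones with alkoxy- and siloxyacetylenes, which has not been shown with an aryloxyacetylene, with a 4-aryloxy-3-alkoxycyclobutenone or with partners of this size. Ring C is closed by a thermal six-electron disrotatory electrocyclisation of 32 that joins the ketene carbon (C2 of ring C) to the aryloxy-bearing terminus (C1), after the [2+2] step has made the C2–C3 and C4–C5 bonds. No stereocentre is created, since the racemic sp3 carbons of 29, 31 and 33 all become sp2 on aromatisation. The selectivity required is the orientation of the ketene–alkyne addition, and it is secured by the polarisation of the ynol ether: its terminal carbon, β to oxygen and nucleophilic, bonds to the electrophilic ketene carbonyl carbon, which places the ring E oxygen para to the ring B oxygen and meta to the new hydroxyl. The two crowded C–O bonds are already present on an sp3 carbon of 29 and on the sp carbon of 16, so only C–C bonds form at the congested site, and the aryl ynol ether, unlike ethoxyacetylene, has no β-hydrogen for retro-ene loss of ketene at the temperature the push-pull cyclobutenone needs.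

Step 17
Reactants: 34 2-(B-half aryloxy)-3-ethoxy-5-(E-half aryloxy)phenol
Product: 35 CNP0294555.0 (target, 24 free hydroxyls)
Conditions: BBr3 (excess, about 40 equiv), CH2Cl2, −78 °C to rt; then H2O, 0 °C; reversed-phase purification under Ar
Reagents that add atoms: none
Why: Lewis acid-mediated ether cleavage with BBr3 (bromide attacks the alkyl group of the boron-complexed ether), which removes the 22 methyl groups and the ethyl group alike and leaves diaryl ether and biaryl bonds intact.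

**Compound list**

1 | 2,4,6-trimethoxybenzaldehyde | COc1cc(OC)c(C=O)c(OC)c1 | starting material
2 | 3-bromo-2,4,6-trimethoxybenzaldehyde | COc1cc(OC)c(C=O)c(OC)c1Br | intermediate
3 | 2,4,6-trimethoxyphenylboronic acid | COc1cc(OC)c(B(O)O)c(OC)c1 | starting material
4 | 2,4,6-trimethoxy-3-(2,4,6-trimethoxyphenyl)benzaldehyde | O=Cc1c(OC)cc(OC)c(-c2c(OC)cc(OC)cc2OC)c1OC | intermediate
5 | 2,4,6-trimethoxy-3-(2,4,6-trimethoxyphenyl)phenyl formate | O=COc1c(OC)cc(OC)c(-c2c(OC)cc(OC)cc2OC)c1OC | intermediate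
6 | 2,4,6-trimethoxy-3-(2,4,6-trimethoxyphenyl)phenol (ArOH) | Oc1c(OC)cc(OC)c(-c2c(OC)cc(OC)cc2OC)c1OC | intermediate
7 | 2,6-difluoro-4-methoxybenzaldehyde | O=Cc1c(F)cc(OC)cc1F | starting material
8 | 2-fluoro-4-methoxy-6-(ArO)benzaldehyde | O=Cc1c(F)cc(OC)cc1Oc1c(OC)cc(OC)c(-c2c(OC)cc(OC)cc2OC)c1OC | intermediate
9 | 4-methoxy-2,6-bis(ArO)benzaldehyde | O=Cc1c(Oc2c(OC)cc(OC)c(-c3c(OC)cc(OC)cc3OC)c2OC)cc(OC)cc1Oc1c(OC)cc(OC)c(-c2c(OC)cc(OC)cc2OC)c1OC | intermediate
10 | 4-methoxy-2,6-bis(ArO)phenyl formate | O=COc1c(Oc2c(OC)cc(OC)c(-c3c(OC)cc(OC)cc3OC)c2OC)cc(OC)cc1Oc1c(OC)cc(OC)c(-c2c(OC)cc(OC)cc2OC)c1OC | intermediate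
11 | 4-methoxy-2,6-bis(ArO)phenol (ring E phenol, rings E-F-G-H-I) | Oc1c(Oc2c(OC)cc(OC)c(-c3c(OC)cc(OC)cc3OC)c2OC)cc(OC)cc1Oc1c(OC)cc(OC)c(-c2c(OC)cc(OC)cc2OC)c1OC | intermediate
12 | trichloroethylene | ClC=C(Cl)Cl | starting material
13 | (E)-1,2-dichlorovinyl 4-methoxy-2,6-bis(ArO)phenyl ether | Cl/C=C(/Cl)Oc1c(Oc2c(OC)cc(OC)c(-c3c(OC)cc(OC)cc3OC)c2OC)cc(OC)cc1Oc1c(OC)cc(OC)c(-c2c(OC)cc(OC)cc2OC)c1OC | intermediate
14 | chloroethynyl 4-methoxy-2,6-bis(ArO)phenyl ether | ClC#COc1c(Oc2c(OC)cc(OC)c(-c3c(OC)cc(OC)cc3OC)c2OC)cc(OC)cc1Oc1c(OC)cc(OC)c(-c2c(OC)cc(OC)cc2OC)c1OC | intermediate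
15 | lithium (E-half aryloxy)acetylide | [Li]C#COc1c(Oc2c(OC)cc(OC)c(-c3c(OC)cc(OC)cc3OC)c2OC)cc(OC)cc1Oc1c(OC)cc(OC)c(-c2c(OC)cc(OC)cc2OC)c1OC | intermediate
16 | ethynyl 4-methoxy-2,6-bis(ArO)phenyl ether (ynol ether of the ring E half) | C#COc1c(Oc2c(OC)cc(OC)c(-c3c(OC)cc(OC)cc3OC)c2OC)cc(OC)cc1Oc1c(OC)cc(OC)c(-c2c(OC)cc(OC)cc2OC)c1OC | intermediate
17 | 2-benzyloxy-4-methoxy-6-(ArO)benzaldehyde | O=Cc1c(OCc2ccccc2)cc(OC)cc1Oc1c(OC)cc(OC)c(-c2c(OC)cc(OC)cc2OC)c1OC | intermediate
18 | 2-benzyloxy-4-methoxy-6-(ArO)phenyl formate | O=COc1c(OCc2ccccc2)cc(OC)cc1Oc1c(OC)cc(OC)c(-c2c(OC)cc(OC)cc2OC)c1OC | intermediate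
19 | 2-benzyloxy-4-methoxy-6-(ArO)phenol | Oc1c(OCc2ccccc2)cc(OC)cc1Oc1c(OC)cc(OC)c(-c2c(OC)cc(OC)cc2OC)c1OC | intermediate
20 | 1-iodo-3,5-dimethoxybenzene | COc1cc(I)cc(OC)c1 | starting material
21 | 1-benzyloxy-2-(3,5-dimethoxyphenoxy)-5-methoxy-3-(ArO)benzene | COc1cc(OC)cc(Oc2c(OCc3ccccc3)cc(OC)cc2Oc2c(OC)cc(OC)c(-c3c(OC)cc(OC)cc3OC)c2OC)c1 | intermediate
22 | 2-(3,5-dimethoxyphenoxy)-5-methoxy-3-(ArO)phenol (ring B phenol, rings A-B-D-J) | COc1cc(OC)cc(Oc2c(O)cc(OC)cc2Oc2c(OC)cc(OC)c(-c3c(OC)cc(OC)cc3OC)c2OC)c1 | intermediate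
23 | methyl bromoacetate | COC(=O)CBr | starting material
24 | methyl (B-half aryloxy)acetate | COc1cc(OC)cc(Oc2c(OCC(=O)OC)cc(OC)cc2Oc2c(OC)cc(OC)c(-c3c(OC)cc(OC)cc3OC)c2OC)c1 | intermediate
25 | (B-half aryloxy)acetic acid | COc1cc(OC)cc(Oc2c(OCC(=O)O)cc(OC)cc2Oc2c(OC)cc(OC)c(-c3c(OC)cc(OC)cc3OC)c2OC)c1 | intermediate
26 | ethoxyacetylene | C#COCC | starting material
27 | (B-half aryloxy)acetyl chloride | COc1cc(OC)cc(Oc2c(OCC(=O)Cl)cc(OC)cc2Oc2c(OC)cc(OC)c(-c3c(OC)cc(OC)cc3OC)c2OC)c1 | intermediate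
28 | (B-half aryloxy)ketene | COc1cc(OC)cc(Oc2c(OC=C=O)cc(OC)cc2Oc2c(OC)cc(OC)c(-c3c(OC)cc(OC)cc3OC)c2OC)c1 | intermediate
29 | 4-(B-half aryloxy)-3-ethoxycyclobut-2-en-1-one (racemic) | COc1cc(OC)cc(Oc2c(OC3C(=O)C=C3OCC)cc(OC)cc2Oc2c(OC)cc(OC)c(-c3c(OC)cc(OC)cc3OC)c2OC)c1 | intermediate
30 | (3Z)-4-(B-half aryloxy)-3-ethoxybuta-1,3-dien-1-one (vinylketene, aryloxy cis to ethoxy, expected geometry) | COc1cc(OC)cc(Oc2c(O/C=C(\OCC)C=C=O)cc(OC)cc2Oc2c(OC)cc(OC)c(-c3c(OC)cc(OC)cc3OC)c2OC)c1 | intermediate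
31 | 4-[(Z)-2-(B-half aryloxy)-1-ethoxyvinyl]-3-(E-half aryloxy)cyclobut-2-en-1-one (racemic) | COc1cc(OC)cc(Oc2c(O/C=C(\OCC)C3C(=O)C=C3Oc3c(Oc4c(OC)cc(OC)c(-c5c(OC)cc(OC)cc5OC)c4OC)cc(OC)cc3Oc3c(OC)cc(OC)c(-c4c(OC)cc(OC)cc4OC)c3OC)cc(OC)cc2Oc2c(OC)cc(OC)c(-c3c(OC)cc(OC)cc3OC)c2OC)c1 | intermediate
32 | (3E,5Z)-6-(B-half aryloxy)-5-ethoxy-3-(E-half aryloxy)hexa-1,3,5-trien-1-one (dienylketene, ketene and enol ether arm cis on the central double bond) | COc1cc(OC)cc(Oc2c(O/C=C(\OCC)/C=C(Oc3c(Oc4c(OC)cc(OC)c(-c5c(OC)cc(OC)cc5OC)c4OC)cc(OC)cc3Oc3c(OC)cc(OC)c(-c4c(OC)cc(OC)cc4OC)c3OC)\C=C=O)cc(OC)cc2Oc2c(OC)cc(OC)c(-c3c(OC)cc(OC)cc3OC)c2OC)c1 | intermediate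
33 | 6-(B-half aryloxy)-5-ethoxy-3-(E-half aryloxy)cyclohexa-2,4-dien-1-one (racemic) | COc1cc(OC)cc(Oc2c(OC3C(=O)C=C(Oc4c(Oc5c(OC)cc(OC)c(-c6c(OC)cc(OC)cc6OC)c5OC)cc(OC)cc4Oc4c(OC)cc(OC)c(-c5c(OC)cc(OC)cc5OC)c4OC)C=C3OCC)cc(OC)cc2Oc2c(OC)cc(OC)c(-c3c(OC)cc(OC)cc3OC)c2OC)c1 | intermediate
34 | 2-(B-half aryloxy)-3-ethoxy-5-(E-half aryloxy)phenol (ten-ring phenol, one ethyl and 22 methyl ethers) | COc1cc(OC)cc(Oc2c(Oc3c(O)cc(Oc4c(Oc5c(OC)cc(OC)c(-c6c(OC)cc(OC)cc6OC)c5OC)cc(OC)cc4Oc4c(OC)cc(OC)c(-c5c(OC)cc(OC)cc5OC)c4OC)cc3OCC)cc(OC)cc2Oc2c(OC)cc(OC)c(-c3c(OC)cc(OC)cc3OC)c2OC)c1 | intermediate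
35 | CNP0294555.0 | Oc1cc(O)cc(Oc2c(Oc3c(O)cc(Oc4c(Oc5c(O)cc(O)c(-c6c(O)cc(O)cc6O)c5O)cc(O)cc4Oc4c(O)cc(O)c(-c5c(O)cc(O)cc5O)c4O)cc3O)cc(O)cc2Oc2c(O)cc(O)c(-c3c(O)cc(O)cc3O)c2O)c1 | target

**Step count and risks**

Total step count: 17. Longest linear sequence: 13 steps (1 → 2 → 4 → 6 → 8 → 17 → 19 → 21 → 22 → 24 → 25 → 29 → 34 → 35; steps 1–4 and 9–17).

Steps most likely to fail:

1. Step 16 (bears the label). What may go wrong: the donor-stabilised cyclobutenone opens only slowly, and the shielded, weakly nucleophilic aryl ynol ether may capture vinylketene 30 too slowly, so that 30 dimerises or acylates the product phenol. Fallback, known chemistry only (SNAr, copper-catalysed etherification, Baeyer–Villiger oxidation), with ring C brought in as a bought arene; it sets out from 8 and 11 and comes back at 35. Aldehyde 8 is treated with 4-bromo-2,6-dimethoxyphenol (Cs2CO3, DMF, 100 °C, SNAr) to give 2-(4-bromo-2,6-dimethoxyphenoxy)-4-methoxy-6-(ArO)benzaldehyde F1, which already carries ring C on the ring B oxygen. Ullmann-type etherification of the unhindered bromide of F1 with phenol 11 (CuI, N,N-dimethylglycine, Cs2CO3, dioxane, 110 °C) should give the nine-ring aldehyde F2. Baeyer–Villiger oxidation (mCPBA) should give the nine-ring formate F3 and methanolysis the nine-ring phenol F4, which is arylated with 20 as in step 11 to the 24-fold methyl ether of the target F5. BBr3 as in step 17 then gives 35.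

2. Step 15. What may go wrong: aryloxyketene 28 dimerises, or the acid chloride cyclises onto its electron-rich ring, faster than the ketene is trapped by ethoxyacetylene. Fallback, which bypasses 29 and makes vinylketene 30 by 1,4-dehydrochlorination; it sets out from 22 and comes back at 34. Phenol 22 is alkylated with commercial ethyl (E)-4-chloro-3-ethoxybut-2-enoate (K2CO3, NaI cat., DMF, 50 °C) to ethyl (E)-4-(B-half aryloxy)-3-ethoxybut-2-enoate F6, saponified (LiOH, then HCl) to (E)-4-(B-half aryloxy)-3-ethoxybut-2-enoic acid F7 and converted with (COCl)2 into (E)-4-(B-half aryloxy)-3-ethoxybut-2-enoyl chloride F8. Slow addition of Et3N to F8 and ynol ether 16 in toluene (rt, then 80–110 °C) should remove HCl across the four-carbon chain and generate vinylketene 30 directly, from which the cascade of step 16 runs on to 34.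

3. Step 11. What may go wrong: the coupling stalls at the doubly flanked oxygen, or the electron-rich phenol is oxidised under hot basic copper conditions. Fallback, a metal-free arylation with a diaryliodonium salt; it sets out from 19 and 20 and comes back at 21. Iodide 20 is oxidised (mCPBA, TsOH·H2O, MeCN) and condensed in the same flask with 1,3,5-trimethoxybenzene to (3,5-dimethoxyphenyl)(2,4,6-trimethoxyphenyl)iodonium tosylate F9. The potassium phenoxide of 19 (t-BuOK, toluene, rt to 50 °C) adds to the trivalent iodine and ligand coupling should transfer the less electron-rich 3,5-dimethoxyphenyl group to oxygen, giving 21.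

**Further compounds**

F1 | step 16 | 2-(4-bromo-2,6-dimethoxyphenoxy)-4-methoxy-6-(ArO)benzaldehyde | O=Cc1c(Oc2c(OC)cc(Br)cc2OC)cc(OC)cc1Oc1c(OC)cc(OC)c(-c2c(OC)cc(OC)cc2OC)c1OC
F2 | step 16 | 2-[2,6-dimethoxy-4-(E-half aryloxy)phenoxy]-4-methoxy-6-(ArO)benzaldehyde (nine-ring aldehyde) | O=Cc1c(Oc2c(OC)cc(Oc3c(Oc4c(OC)cc(OC)c(-c5c(OC)cc(OC)cc5OC)c4OC)cc(OC)cc3Oc3c(OC)cc(OC)c(-c4c(OC)cc(OC)cc4OC)c3OC)cc2OC)cc(OC)cc1Oc1c(OC)cc(OC)c(-c2c(OC)cc(OC)cc2OC)c1OC
F3 | step 16 | 2-[2,6-dimethoxy-4-(E-half aryloxy)phenoxy]-4-methoxy-6-(ArO)phenyl formate (nine-ring formate) | O=COc1c(Oc2c(OC)cc(Oc3c(Oc4c(OC)cc(OC)c(-c5c(OC)cc(OC)cc5OC)c4OC)cc(OC)cc3Oc3c(OC)cc(OC)c(-c4c(OC)cc(OC)cc4OC)c3OC)cc2OC)cc(OC)cc1Oc1c(OC)cc(OC)c(-c2c(OC)cc(OC)cc2OC)c1OC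
F4 | step 16 | 2-[2,6-dimethoxy-4-(E-half aryloxy)phenoxy]-4-methoxy-6-(ArO)phenol (nine-ring phenol) | Oc1c(Oc2c(OC)cc(Oc3c(Oc4c(OC)cc(OC)c(-c5c(OC)cc(OC)cc5OC)c4OC)cc(OC)cc3Oc3c(OC)cc(OC)c(-c4c(OC)cc(OC)cc4OC)c3OC)cc2OC)cc(OC)cc1Oc1c(OC)cc(OC)c(-c2c(OC)cc(OC)cc2OC)c1OC
F5 | step 16 | 24-fold methyl ether of the target | COc1cc(OC)cc(Oc2c(Oc3c(OC)cc(Oc4c(Oc5c(OC)cc(OC)c(-c6c(OC)cc(OC)cc6OC)c5OC)cc(OC)cc4Oc4c(OC)cc(OC)c(-c5c(OC)cc(OC)cc5OC)c4OC)cc3OC)cc(OC)cc2Oc2c(OC)cc(OC)c(-c3c(OC)cc(OC)cc3OC)c2OC)c1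
F6 | step 15 | ethyl (E)-4-(B-half aryloxy)-3-ethoxybut-2-enoate | COc1cc(OC)cc(Oc2c(OC/C(OCC)=C\C(=O)OCC)cc(OC)cc2Oc2c(OC)cc(OC)c(-c3c(OC)cc(OC)cc3OC)c2OC)c1
F7 | step 15 | (E)-4-(B-half aryloxy)-3-ethoxybut-2-enoic acid | COc1cc(OC)cc(Oc2c(OC/C(OCC)=C\C(=O)O)cc(OC)cc2Oc2c(OC)cc(OC)c(-c3c(OC)cc(OC)cc3OC)c2OC)c1
F8 | step 15 | (E)-4-(B-half aryloxy)-3-ethoxybut-2-enoyl chloride | COc1cc(OC)cc(Oc2c(OC/C(OCC)=C\C(=O)Cl)cc(OC)cc2Oc2c(OC)cc(OC)c(-c3c(OC)cc(OC)cc3OC)c2OC)c1
F9 | step 11 | (3,5-dimethoxyphenyl)(2,4,6-trimethoxyphenyl)iodonium tosylate | COc1cc(OC)cc([I+]c2c(OC)cc(OC)cc2OC)c1.Cc1ccc(S(=O)(=O)[O-])cc1
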